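The plan rests on cutting the C2–C1′ bond, the only link between the doubly sulfated catechol ring B and the chromone (rings A and C). The key step, a base-free oxidative Heck arylation catalysed by divalent palladium, joins the C2–H of a 5,7-bis(benzyloxy)chromone to a 3,4-bis(trichloroethyl sulfate)phenylboronic acid. This finishes the flavone skeleton in one operation with the sulfate regiochemistry already fixed. It exploits the fact that C2 is the β-carbon of the vinylogous ester O1–C2=C3–C4=O of ring C, where an aryl–palladium bond adds, leaving C3 free for later dioxirane hydroxylation. One reductive step then removes benzyl and trichloroethyl groups together.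

Key step: step 5

Assumption: the target is drawn as the free bis(hydrogen sulfate); it is obtained and stored as its diammonium salt, which is the same compound in its stable ionised form, and 3,4-dihydroxyphenylboronic acid pinacol ester is taken as a catalogue compound.

Step 1
Reactants: 1 phloroacetophenone (2,4,6-trihydroxyacetophenone)
Product: 2 dibenzyl ketone (4,6-bis(benzyloxy)-2-hydroxyacetophenone)
Conditions: BnBr (2.1 equiv), K2CO3 (2.2 equiv), DMF, 0 °C to rt
Reagents that add atoms: benzyl bromide, BrCc1ccccc1
Why: Williamson ether synthesis in which the 4-hydroxyl and one of the two equivalent ortho hydroxyls are alkylated, while the remaining ortho hydroxyl, hydrogen-bonded to the acetyl carbonyl and therefore the least nucleophilic, should stay free when only two equivalents of benzyl bromide are offered.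

Step 2
Reactants: 2 dibenzyl ketone (4,6-bis(benzyloxy)-2-hydroxyacetophenone)
Product: 4 chromone (5,7-bis(benzyloxy)-4H-chromen-4-one), via enaminone 3 (not isolated)
Conditions: DMF-DMA (3 equiv), toluene, 100 °C; evaporate; conc. HCl, CH2Cl2, 40 °C
Reagents that add atoms: N,N-dimethylformamide dimethyl acetal, COC(OC)N(C)C
Why: Enaminone chromone synthesis, in which condensation of the methyl ketone with the amide acetal supplies the future C2 and acid then drives the 6-endo-trig addition of the phenol to the enaminone β-carbon with loss of dimethylamine, closing ring C through the O1–C2 bond; the E geometry of 3 is of no consequence.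

Step 3
Reactants: 5 catechol boronate (3,4-dihydroxyphenylboronic acid pinacol ester)
Product: 6 sulfated boronate (pinacol ester of 3,4-bis[(2,2,2-trichloroethoxy)sulfonyloxy]phenylboronic acid)
Conditions: Cl3CCH2OSO2Cl (2.6 equiv), Et3N (2.6 equiv), DMAP (1 equiv), THF, 0 °C to rt, 5 added slowly to the reagent
Reagents that add atoms: 2,2,2-trichloroethyl chlorosulfate, O=S(=O)(Cl)OCC(Cl)(Cl)Cl
Why: DMAP-mediated sulfuryl transfer (aryl sulfate diester formation) to the only two hydroxyls in the molecule, so that no regiochemical question arises, with slow addition of the catechol to excess reagent intended to outrun closure of the monosulfate to a cyclic catechol sulfate.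

Step 4
Reactants: 6 sulfated boronate (pinacol ester of 3,4-bis[(2,2,2-trichloroethoxy)sulfonyloxy]phenylboronic acid)
Product: 7 sulfated boronic acid (3,4-bis[(2,2,2-trichloroethoxy)sulfonyloxy]phenylboronic acid)
Conditions: NaIO4 (3 equiv), 1 M HCl, THF/H2O (4:1), rt
Reagents that add atoms: water, O
Why: Oxidative pinacol boronate deprotection, in which periodate cleaves the pinacol released in the hydrolysis equilibrium and so pulls the ester over to the free boronic acid under acidic conditions that aryl trichloroethyl sulfates tolerate; the free acid is wanted because it transmetalates to divalent palladium without base far more readily than the pinacol ester.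

Step 5
Reactants: 4 chromone (5,7-bis(benzyloxy)-4H-chromen-4-one); 7 sulfated boronic acid (3,4-bis[(2,2,2-trichloroethoxy)sulfonyloxy]phenylboronic acid)
Product: 8 flavone (5,7-bis(benzyloxy)flavone 3',4'-bis(2,2,2-trichloroethyl sulfate))
Conditions: 7 (2.5 equiv, in portions), Pd(OAc)2 (10 mol%), 2,9-dimethyl-1,10-phenanthroline (12 mol%), O2 (1 atm), DMA, 60 °C
Reagents that add atoms: none
Why: Oxidative Heck (boron Heck) reaction: the aryl group of 7 passes from boron to divalent palladium, the aryl–palladium species adds syn across C2=C3 of 4 with the aryl at the β-carbon C2 and the metal at C3, the C-bound palladium enolate equilibrates through its O-bound form so that the C2 hydrogen can leave as palladium hydride, and oxygen returns zerovalent palladium to the divalent state. The closest known reaction type is the ligand-supported aerobic C2–H arylation of chromones with arylboronic acids to flavones, together with the analogous boron Heck reaction of cyclic enones. No ring is closed and no stereocentre is formed; the step only forges C2–C1′ between two finished halves. The selectivity needed is arylation at C2 and not at C3, C6 or C8, and it is secured by the polarisation of the vinylogous ester O1–C2=C3–C4=O, which sends the aryl to C2 and palladium to the enolate carbon C3, while the boron atom fixes the point of attachment on ring B. The medium is free of base and nucleophiles, so the trichloroethyl sulfate diesters and the benzyl ethers should pass unchanged, and the excess of 7 added in portions offsets homocoupling and ipso-oxidation.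

Step 6
Reactants: 8 flavone (5,7-bis(benzyloxy)flavone 3',4'-bis(2,2,2-trichloroethyl sulfate))
Product: 10 flavonol (5,7-bis(benzyloxy)-3-hydroxyflavone 3',4'-bis(2,2,2-trichloroethyl sulfate)), via flavone 2,3-epoxide 9 (not isolated)
Conditions: DMDO (acetone solution, 3–5 equiv, in portions), CH2Cl2, 0 °C to rt; evaporate; TsOH·H2O (0.1 equiv), CH2Cl2, rt
Reagents that add atoms: dimethyldioxirane, CC1(C)OO1
Why: Neutral dioxirane epoxidation of the enol-ether-like C2=C3 bond followed by acid-catalysed epoxide opening at C2 (cation stabilised by O1) and loss of the C3 hydrogen, the established 3-hydroxylation of benzyl-protected flavones; the racemic cis-fused epoxide stereocentres disappear on opening and the sulfate diesters are inert to both reagents.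

Step 7
Reactants: 10 flavonol (5,7-bis(benzyloxy)-3-hydroxyflavone 3',4'-bis(2,2,2-trichloroethyl sulfate))
Product: 11 target quercetin 3',4'-bis(hydrogen sulfate)
Conditions: 10% Pd/C, HCO2NH4 (12 equiv), MeOH/THF, rt; filter; C18 chromatography (aqueous NH4OAc/MeOH), lyophilise as the diammonium salt; Dowex 50W (H+ form), H2O, 0 °C only if the free acid is wanted
Reagents that add atoms: none
Why: Catalytic transfer hydrogenolysis in which palladium hydride cleaves both benzyl ethers and reductive β-elimination of chloride fragments both trichloroethyl groups to 1,1-dichloroethene, releasing the aryl sulfate monoesters as ammonium salts in a neutral, formate-buffered medium that should spare the acid-labile sulfates and the flavonol double bond.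

Compound list
1 | 2,4,6-trihydroxyacetophenone (phloroacetophenone) | CC(=O)c1c(O)cc(O)cc1O | starting material
2 | 4,6-bis(benzyloxy)-2-hydroxyacetophenone | CC(=O)c1c(O)cc(OCc2ccccc2)cc1OCc1ccccc1 | intermediate
3 | (E)-1-[2,4-bis(benzyloxy)-6-hydroxyphenyl]-3-(dimethylamino)prop-2-en-1-one (enaminone, not isolated) | CN(C)/C=C/C(=O)c1c(O)cc(OCc2ccccc2)cc1OCc1ccccc1 | intermediate
4 | 5,7-bis(benzyloxy)-4H-chromen-4-one | O=c1ccoc2cc(OCc3ccccc3)cc(OCc3ccccc3)c12 | intermediate
5 | 3,4-dihydroxyphenylboronic acid pinacol ester | CC1(C)OB(c2ccc(O)c(O)c2)OC1(C)C | starting material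
6 | 3,4-bis[(2,2,2-trichloroethoxy)sulfonyloxy]phenylboronic acid pinacol ester | CC1(C)OB(c2ccc(OS(=O)(=O)OCC(Cl)(Cl)Cl)c(OS(=O)(=O)OCC(Cl)(Cl)Cl)c2)OC1(C)C | intermediate
7 | 3,4-bis[(2,2,2-trichloroethoxy)sulfonyloxy]phenylboronic acid | OB(O)c1ccc(OS(=O)(=O)OCC(Cl)(Cl)Cl)c(OS(=O)(=O)OCC(Cl)(Cl)Cl)c1 | intermediate
8 | 5,7-bis(benzyloxy)flavone 3',4'-bis(2,2,2-trichloroethyl sulfate) | O=c1cc(-c2ccc(OS(=O)(=O)OCC(Cl)(Cl)Cl)c(OS(=O)(=O)OCC(Cl)(Cl)Cl)c2)oc2cc(OCc3ccccc3)cc(OCc3ccccc3)c12 | intermediate
9 | 2,3-epoxide of 8 (racemic, cis-fused, one enantiomer drawn, not isolated) | O=C1[C@H]2O[C@@]2(c3ccc(OS(=O)(=O)OCC(Cl)(Cl)Cl)c(OS(=O)(=O)OCC(Cl)(Cl)Cl)c3)Oc2cc(OCc3ccccc3)cc(OCc3ccccc3)c12 | intermediate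
10 | 5,7-bis(benzyloxy)-3-hydroxyflavone 3',4'-bis(2,2,2-trichloroethyl sulfate) | O=c1c(O)c(-c2ccc(OS(=O)(=O)OCC(Cl)(Cl)Cl)c(OS(=O)(=O)OCC(Cl)(Cl)Cl)c2)oc2cc(OCc3ccccc3)cc(OCc3ccccc3)c12 | intermediate
11 | quercetin 3',4'-bis(hydrogen sulfate) | O=c1c(O)c(-c2ccc(OS(=O)(=O)O)c(OS(=O)(=O)O)c2)oc2cc(O)cc(O)c12 | target

Total step count: 7
Longest linear sequence: 5 steps (steps 1, 2, 5, 6, 7 from compound 1; equally steps 3, 4, 5, 6, 7 from compound 5)

Steps most likely to fail

Step 5. The boron partner may be consumed by homocoupling and ipso-oxidation under oxygen faster than the aryl–palladium species inserts into the electron-rich chromone. Transient zerovalent palladium may also attack the C–Cl bonds of the trichloroethyl groups. The fallback sets out from 4 and 7 and makes the same C2–C1′ bond with no redox change at the metal. Conjugate addition catalysed by divalent palladium (Pd(O2CCF3)2, 2,2'-bipyridine, NH4PF6, H2O, 1,2-dichloroethane, 60 °C) ends by protonation of the palladium enolate and should give racemic 5,7-bis(benzyloxy)flavanone 3',4'-bis(2,2,2-trichloroethyl sulfate) F1. Dehydrogenation of F1 with DDQ in dioxane at 90 °C then returns the route to 8.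

Step 6. The electrophilic epoxidation may be sluggish because the electron-poor ring B deactivates C2=C3, and long exposure to the dioxirane may oxidise the benzylic positions of the benzyl ethers. The fallback sets out from 4 and 7 through the flavanone F1 described above. Soft enolisation (TMSOTf, Et3N, CH2Cl2, 0 °C) should give the silyl enol ether 5,7-bis(benzyloxy)-4-(trimethylsilyloxy)flav-3-ene 3',4'-bis(2,2,2-trichloroethyl sulfate) F2. Its electron-rich double bond should take up oxygen readily in a Rubottom oxidation (DMDO, acetone, −20 °C, then dilute citric acid) to give racemic trans-5,7-bis(benzyloxy)-3-hydroxyflavanone 3',4'-bis(2,2,2-trichloroethyl sulfate) F3. Dehydrogenation of F3 with iodine and KOAc in acetic acid, the classical passage from dihydroflavonols to flavonols, rejoins the route at 10.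

Step 7. Hydrodechlorination on palladium may stall at dichloroethyl or chloroethyl sulfate esters that no longer fragment, released chloride may slow the debenzylation, and sulfate may be lost if the mixture turns acidic during work-up. The fallback sets out from 10 and separates the two reductions. Zn dust and HCO2NH4 in MeOH/THF at rt remove only the trichloroethyl groups by two-electron reductive fragmentation and should give 5,7-di-O-benzylquercetin 3',4'-bis(hydrogen sulfate) F4, handled as its diammonium salt. Hydrogenolysis of F4 (H2 1 atm, Pd(OH)2/C, MeOH/H2O buffered with NH4HCO3) should then free the 5- and 7-hydroxyls and arrive at 11.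

Further compounds
F1 | step 5 | racemic 5,7-bis(benzyloxy)flavanone 3',4'-bis(2,2,2-trichloroethyl sulfate) | O=C1CC(c2ccc(OS(=O)(=O)OCC(Cl)(Cl)Cl)c(OS(=O)(=O)OCC(Cl)(Cl)Cl)c2)Oc2cc(OCc3ccccc3)cc(OCc3ccccc3)c12
F2 | step 6 | racemic 5,7-bis(benzyloxy)-4-(trimethylsilyloxy)flav-3-ene 3',4'-bis(2,2,2-trichloroethyl sulfate) | C[Si](C)(C)OC1=CC(c2ccc(OS(=O)(=O)OCC(Cl)(Cl)Cl)c(OS(=O)(=O)OCC(Cl)(Cl)Cl)c2)Oc2cc(OCc3ccccc3)cc(OCc3ccccc3)c12
F3 | step 6 | racemic trans-5,7-bis(benzyloxy)-3-hydroxyflavanone 3',4'-bis(2,2,2-trichloroethyl sulfate) (2R,3R enantiomer drawn) | c1cc(OS(=O)(=O)OCC(Cl)(Cl)Cl)c(OS(=O)(=O)OCC(Cl)(Cl)Cl)cc1[C@@H]1[C@@H](O)C(=O)c2c(OCc3ccccc3)cc(OCc3ccccc3)cc2O1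
F4 | step 7 | 5,7-di-O-benzylquercetin 3',4'-bis(hydrogen sulfate) | O=c1c(O)c(-c2ccc(OS(=O)(=O)O)c(OS(=O)(=O)O)c2)oc2cc(OCc3ccccc3)cc(OCc3ccccc3)c12
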